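A direct plan would form the depside ester last, at its acyl–oxygen bond: 3-formyl-2-hydroxy-4-methoxy-6-methylbenzoic acid A1 would be activated with a carbodiimide and joined to the 5-hydroxyl of tert-butyl 3-formyl-2,4,5-trihydroxy-6-methylbenzoate A2, and acid would then cleave the tert-butyl ester of the product A3. Its weakest steps would be (a) the supply of A2, a fully substituted catechol aldehyde that would cost a ring synthesis with late dehydrogenation, many steps for one extra oxygen; (b) the esterification, where two di-ortho-substituted partners would have to meet while O4' competes, so that the site would rest on hydrogen bonding alone; (c) the handling of A2, which would oxidise in air.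

The depside is cut at the aryl C5'–O bond of ring B, not at the acyl–O bond. Ring B enters as benzyl haematommate, whose only unsubstituted carbon, C5', lies ortho to O4' and para to O2' with both acceptors (C3'-CHO, C1'-CO2Bn) meta; its phenoxide takes an aroyloxy group from the symmetrical diaroyl peroxide of the protected ring A acid. One operation thus installs the fifth oxygen of ring B, completes its hexasubstitution and forms the hindered ester, with the position fixed by the vacancy at C5'. No catechol is ever free, no ring is built or dehydrogenated, and no crowded acid has to acylate a crowded phenol in competition with a neighbouring hydroxyl.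

Key step: step 10

Assumption: the monosodium salt of benzyl haematommate is drawn with its charge on O4'; the outcome should not depend on which hydroxyl is ionised, because C5' is ortho to one oxygen and para to the other.

Step 1
Reactants: 1 methyl 2,4-dihydroxy-6-methylbenzoate (methyl orsellinate)
Product: 2 methyl 2-hydroxy-4-methoxy-6-methylbenzoate
Conditions: MeI (1.05 equiv), K2CO3 (1.05 equiv), acetone, reflux
Reagents that add atoms: iodomethane, CI
Why: Williamson etherification in which one equivalent of base and MeI should reach only the 4-OH, the more acidic hydroxyl (para to the ester) and the one not tied up in a hydrogen bond to the ester carbonyl.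

Step 2
Reactants: 2 methyl 2-hydroxy-4-methoxy-6-methylbenzoate
Product: 4 methyl 3-formyl-2-hydroxy-4-methoxy-6-methylbenzoate, via hydroxymethyl phenol 3 (not isolated)
Conditions: MgCl2 (anhydrous), Et3N, (CH2O)n, MeCN, reflux; 1 M HCl work-up
Reagents that add atoms: paraformaldehyde (reacts as formaldehyde), C=O
Why: Magnesium-mediated ortho-formylation of a phenol (Casnati–Skattebøl reaction), in which formaldehyde is delivered within the magnesium phenoxide to C3, the only free position ortho to the phenol oxygen, and the hydroxymethyl stage 3 is oxidised by a second formaldehyde through hydride transfer, so that the C5 isomer cannot form.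

Step 3
Reactants: 4 methyl 3-formyl-2-hydroxy-4-methoxy-6-methylbenzoate
Product: 5 methyl 2-(benzyloxy)-3-formyl-4-methoxy-6-methylbenzoate
Conditions: BnBr (1.3 equiv), K2CO3 (1.5 equiv), DMF, 60 °C
Reagents that add atoms: benzyl bromide, BrCc1ccccc1
Why: Williamson O-benzylation of the chelated 2-OH (K2CO3 in warm DMF overcomes the hydrogen bonds), which removes the only nucleophilic and acidic site of ring A before the peroxide chemistry and places a second ortho substituent beside the future peroxide carbonyl.

Step 4
Reactants: 5 methyl 2-(benzyloxy)-3-formyl-4-methoxy-6-methylbenzoate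
Product: 6 methyl 2-(benzyloxy)-3-(5,5-dimethyl-1,3-dioxan-2-yl)-4-methoxy-6-methylbenzoate
Conditions: 2,2-dimethylpropane-1,3-diol (3 equiv), TsOH·H2O (5 mol %), toluene, reflux, Dean–Stark trap; Et3N quench
Reagents that add atoms: 2,2-dimethylpropane-1,3-diol, CC(C)(CO)CO
Why: Acid-catalysed acetalisation driven by azeotropic removal of water, needed because the free 2,6-dioxygenated benzaldehyde would be at risk of a Cannizzaro reaction in step 5 and of Baeyer–Villiger (Dakin-type) oxidation once the ring carries a peroxy acid group in step 6, whereas the neopentyl glycol acetal is inert to base and to peroxides.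

Step 5
Reactants: 6 methyl 2-(benzyloxy)-3-(5,5-dimethyl-1,3-dioxan-2-yl)-4-methoxy-6-methylbenzoate
Product: 7 2-(benzyloxy)-3-(5,5-dimethyl-1,3-dioxan-2-yl)-4-methoxy-6-methylbenzoic acid
Conditions: KOH (10 equiv), DMSO–H2O (4:1), 90 °C; then 0 °C, 1 M KHSO4 to pH 4–5, immediate extraction
Reagents that add atoms: potassium hydroxide, [K+].[OH-]
Why: Saponification of a di-ortho-substituted methyl benzoate by poorly solvated hydroxide in aqueous DMSO, to which the acetal and both ethers are inert, followed by a cold and only weakly acidic work-up that should leave the acid-labile acetal in place.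

Step 6
Reactants: 7 2-(benzyloxy)-3-(5,5-dimethyl-1,3-dioxan-2-yl)-4-methoxy-6-methylbenzoic acid
Product: 8 2-(benzyloxy)-3-(5,5-dimethyl-1,3-dioxan-2-yl)-4-methoxy-6-methylperoxybenzoic acid
Conditions: half of the batch of 7; urea–hydrogen peroxide adduct (6 equiv), THF, −15 °C, dark; DCC (1.1 equiv) added slowly, −15 → 0 °C; filtered cold; CH2Cl2, cold water wash, Na2SO4; assayed by iodometry and kept as a cold CH2Cl2 solution
Reagents that add atoms: hydrogen peroxide (as its urea adduct), OO
Why: Carbodiimide-mediated perhydrolysis of a carboxylic acid, in which the O-acylisourea formed from 7 and DCC is attacked by hydrogen peroxide, a small α-effect nucleophile kept in large excess so that it outruns the bulkier peroxy acid for the activated acid, under neutral, anhydrous and cold conditions that should spare the acetal.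

Step 7
Reactants: 7 2-(benzyloxy)-3-(5,5-dimethyl-1,3-dioxan-2-yl)-4-methoxy-6-methylbenzoic acid; 8 2-(benzyloxy)-3-(5,5-dimethyl-1,3-dioxan-2-yl)-4-methoxy-6-methylperoxybenzoic acid
Product: 9 bis[2-(benzyloxy)-3-(5,5-dimethyl-1,3-dioxan-2-yl)-4-methoxy-6-methylbenzoyl] peroxide
Conditions: second half of the batch of 7 (1.0 equiv), 8 (1.0 equiv by assay), DCC (1.05 equiv), CH2Cl2, −15 → 0 °C, dark, no amine catalyst; filtered cold; kept in solution, assayed by iodometry and used at once
Reagents that add atoms: none
Why: Carbodiimide-mediated acylation of a peroxy acid by a carboxylic acid (the coupling used for diacyl peroxides), in which the terminal α-effect oxygen of 8 attacks the O-acylisourea of the second molecule of 7 and DCC takes up the water, one molecule of each partner giving the symmetrical peroxide under neutral, cold conditions that should spare the acetal and the electron-rich O–O compound.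

Step 8
Reactants: 10 2,4-dihydroxy-6-methylbenzoic acid (orsellinic acid)
Product: 11 benzyl 2,4-dihydroxy-6-methylbenzoate
Conditions: BnBr (1.05 equiv), KHCO3 (1.1 equiv), DMF, rt
Reagents that add atoms: benzyl bromide, BrCc1ccccc1
Why: SN2 alkylation of the carboxylate, the only group that KHCO3 deprotonates, so that both phenols stay free and the acid is secured against decarboxylation as an ester that hydrogenolysis removes at the end.

Step 9
Reactants: 11 benzyl 2,4-dihydroxy-6-methylbenzoate
Product: 13 benzyl 3-formyl-2,4-dihydroxy-6-methylbenzoate (benzyl haematommate), via α-chloro ether 12 (not isolated)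
Conditions: TiCl4 (2.5 equiv), CH2Cl2, −10 °C; Cl2CHOMe (1.3 equiv), −10 → 0 °C; ice–1 M HCl
Reagents that add atoms: dichloromethyl methyl ether, COC(Cl)Cl; water, O
Why: Rieche formylation under control by tetravalent titanium, which is held as a chelate by the 2-O and the ester carbonyl and also binds the 4-O, so that the electrophile from Cl2CHOMe should enter C3, ortho to both oxygens (the usual site for titanium-mediated formylation of 2-carbonyl phenols), and hydrolysis of α-chloro ether 12 then gives the aldehyde while C5 stays free for step 10.

Step 10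
Reactants: 13 benzyl 3-formyl-2,4-dihydroxy-6-methylbenzoate; 9 bis[2-(benzyloxy)-3-(5,5-dimethyl-1,3-dioxan-2-yl)-4-methoxy-6-methylbenzoyl] peroxide
Product: 17 benzyl 5-{[2-(benzyloxy)-3-formyl-4-methoxy-6-methylbenzoyl]oxy}-3-formyl-2,4-dihydroxy-6-methylbenzoate, via sodium phenoxide 14 (not isolated), via acyloxy dienone 15 (not isolated), via acetal depside 16 (not isolated)
Conditions: 13 (1.2 equiv), NaH (1.2 equiv), THF, 0 °C; 9 (1.0 equiv) in CH2Cl2, −20 → 0 °C, dark; then THF–1 M HCl, rt
Reagents that add atoms: water, O
Why: Ortho-acyloxylation of a phenol by a diaroyl peroxide (the reaction by which dibenzoyl peroxide turns phenols into catechol monobenzoates), run here on the sodium phenoxide 14: the O–O bond is attacked either by C5' directly, as phenoxide carbons attack peroxydisulfate in the Elbs oxidation, or by O4' to give an aryl peroxy ester that shifts its acyloxy group to the ortho carbon in a [3,3] manner, and both paths meet in dienone 15. Only the adduct at C5' carries a ring hydrogen, so it alone can aromatise (to 16) by proton loss to the expelled carboxylate, whereas an adduct at C3' or C1' could only revert or shift again. No ring is closed and no stereocentre remains, the sp3 carbon of 15 being transient. The site selectivity rests on the substrate: C5' is the single unsubstituted carbon of 13, it is ortho to O4' and para to O2', and both acceptors are meta to it, so it should keep the nucleophilicity of a resorcinol carbon. The chemoselectivity for O–O over C=O attack rests on the reagent: each carbonyl of 9 is flanked by OBn and CH3, which should block acyl transfer to the phenoxide, and the acyl group should not end on O4' because oxygen reaches C5' already acylated and the 5'-ester beside a formyl-chelated 4'-OH is also the more stable isomer. Dilute HCl finally hydrolyses the very labile dioxygenated aryl acetal of 16 to 17 without touching the esters.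

Step 11
Reactants: 17 benzyl 5-{[2-(benzyloxy)-3-formyl-4-methoxy-6-methylbenzoyl]oxy}-3-formyl-2,4-dihydroxy-6-methylbenzoate
Product: 18 target
Conditions: H2 (1 atm), 10% Pd/C, EtOAc, rt, followed by TLC and stopped on completion
Reagents that add atoms: none
Why: Catalytic hydrogenolysis of the benzyl ester and of the aryl benzyl ether, both much faster on Pd than reduction of formyl groups that are flanked by oxygen substituents and held in hydrogen bonds, as is usual at the end of depside syntheses; the target has no stereocentre.

## Compound list

1 | methyl 2,4-dihydroxy-6-methylbenzoate (methyl orsellinate) | COC(=O)c1c(C)cc(O)cc1O | starting material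
2 | methyl 2-hydroxy-4-methoxy-6-methylbenzoate | COC(=O)c1c(C)cc(OC)cc1O | intermediate
3 | methyl 2-hydroxy-3-(hydroxymethyl)-4-methoxy-6-methylbenzoate (present as magnesium salt, not isolated) | COC(=O)c1c(C)cc(OC)c(CO)c1O | intermediate
4 | methyl 3-formyl-2-hydroxy-4-methoxy-6-methylbenzoate | COC(=O)c1c(C)cc(OC)c(C=O)c1O | intermediate
5 | methyl 2-(benzyloxy)-3-formyl-4-methoxy-6-methylbenzoate | COC(=O)c1c(C)cc(OC)c(C=O)c1OCc1ccccc1 | intermediate
6 | methyl 2-(benzyloxy)-3-(5,5-dimethyl-1,3-dioxan-2-yl)-4-methoxy-6-methylbenzoate | COC(=O)c1c(C)cc(OC)c(C2OCC(C)(C)CO2)c1OCc1ccccc1 | intermediate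
7 | 2-(benzyloxy)-3-(5,5-dimethyl-1,3-dioxan-2-yl)-4-methoxy-6-methylbenzoic acid | OC(=O)c1c(C)cc(OC)c(C2OCC(C)(C)CO2)c1OCc1ccccc1 | intermediate
8 | 2-(benzyloxy)-3-(5,5-dimethyl-1,3-dioxan-2-yl)-4-methoxy-6-methylperoxybenzoic acid (handled as a cold solution) | OOC(=O)c1c(C)cc(OC)c(C2OCC(C)(C)CO2)c1OCc1ccccc1 | intermediate
9 | bis[2-(benzyloxy)-3-(5,5-dimethyl-1,3-dioxan-2-yl)-4-methoxy-6-methylbenzoyl] peroxide | O=C(OOC(=O)c1c(C)cc(OC)c(C2OCC(C)(C)CO2)c1OCc1ccccc1)c1c(C)cc(OC)c(C2OCC(C)(C)CO2)c1OCc1ccccc1 | intermediate
10 | 2,4-dihydroxy-6-methylbenzoic acid (orsellinic acid) | Cc1cc(O)cc(O)c1C(=O)O | starting material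
11 | benzyl 2,4-dihydroxy-6-methylbenzoate | Cc1cc(O)cc(O)c1C(=O)OCc1ccccc1 | intermediate
12 | benzyl 3-[chloro(methoxy)methyl]-2,4-dihydroxy-6-methylbenzoate (racemic; present as titanium chelate, not isolated) | COC(Cl)c1c(O)cc(C)c(C(=O)OCc2ccccc2)c1O | intermediate
13 | benzyl 3-formyl-2,4-dihydroxy-6-methylbenzoate (benzyl haematommate) | Cc1cc(O)c(C=O)c(O)c1C(=O)OCc1ccccc1 | intermediate
14 | sodium 4-phenoxide of benzyl 3-formyl-2,4-dihydroxy-6-methylbenzoate (not isolated) | [Na+].Cc1cc([O-])c(C=O)c(O)c1C(=O)OCc1ccccc1 | intermediate
15 | benzyl 3-{[2-(benzyloxy)-3-(5,5-dimethyl-1,3-dioxan-2-yl)-4-methoxy-6-methylbenzoyl]oxy}-5-formyl-6-hydroxy-2-methyl-4-oxocyclohexa-1,5-diene-1-carboxylate (racemic at the sp3 carbon; dienone tautomer of 16, not isolated) | CC1=C(C(=O)OCc2ccccc2)C(O)=C(C=O)C(=O)C1OC(=O)c1c(C)cc(OC)c(C2OCC(C)(C)CO2)c1OCc1ccccc1 | intermediate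
16 | benzyl 5-{[2-(benzyloxy)-3-(5,5-dimethyl-1,3-dioxan-2-yl)-4-methoxy-6-methylbenzoyl]oxy}-3-formyl-2,4-dihydroxy-6-methylbenzoate (not isolated) | COc1cc(C)c(C(=O)Oc2c(C)c(C(=O)OCc3ccccc3)c(O)c(C=O)c2O)c(OCc2ccccc2)c1C1OCC(C)(C)CO1 | intermediate
17 | benzyl 5-{[2-(benzyloxy)-3-formyl-4-methoxy-6-methylbenzoyl]oxy}-3-formyl-2,4-dihydroxy-6-methylbenzoate | COc1cc(C)c(C(=O)Oc2c(C)c(C(=O)OCc3ccccc3)c(O)c(C=O)c2O)c(OCc2ccccc2)c1C=O | intermediate
18 | target | COc1cc(C)c(C(=O)Oc2c(C)c(C(=O)O)c(O)c(C=O)c2O)c(O)c1C=O | target

Total step count: 11 (steps 1–7 for ring A, steps 8–9 for ring B, steps 10–11 after convergence). Longest linear sequence: 9 steps (1–7, 10, 11).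

Steps most likely to fail, with fallbacks:

Step 10. The phenoxide might attack a peroxide carbonyl despite the ortho shielding, which would give acyl transfer to O4' and release a peroxy acid that could oxidise the aldehydes. An aryl peroxy ester might also shift its acyloxy group to the formyl-bearing C3', with loss of the formyl group. Finally, the electron-rich peroxide might decompose (homolysis or carboxy inversion) faster than it is attacked. The fallback would set out from 13, use acid 7 and come back at 16. Elbs persulfate oxidation of 13 (K2S2O8, aqueous NaOH, 0 °C → rt), in which C5, para to the 2-phenoxide, attacks the peroxydisulfate oxygen, should give the potassium salt of benzyl 3-formyl-2,4-dihydroxy-6-methyl-5-(sulfooxy)benzoate F1. Hydrolysis of the aryl sulfate with dilute HCl should give benzyl 3-formyl-2,4,5-trihydroxy-6-methylbenzoate F2, to be used at once under argon. Steglich esterification of F2 with 7 (DCC, DMAP cat., CH2Cl2, 0 °C) at the 5-OH, the only hydroxyl outside a hydrogen-bond chelate, should give 16, which the acid treatment of step 10 converts into 17.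

Step 6. The hindered O-acylisourea might rearrange to the N-acylurea before perhydrolysis, the carbodiimide might be consumed by hydrogen peroxide itself, and the acetal might be lost to the free acid in the presence of moisture. The fallback would set out from 7 and come back at 9, so that it replaces steps 6 and 7 together and separates activation from O–O bond formation. Neutral chlorination with 1-chloro-N,N,2-trimethylprop-1-en-1-amine (CH2Cl2, 0 °C) should give 2-(benzyloxy)-3-(5,5-dimethyl-1,3-dioxan-2-yl)-4-methoxy-6-methylbenzoyl chloride F3, and two equivalents of F3 would then be joined by the preformed peroxide dianion of Na2O2 (0.5 equiv, THF–H2O, 0 °C). Should 9 prove too labile to use at all, the fallback given for step 10 bypasses it.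

Step 11. A formyl group might be reduced to hydroxymethyl or methyl before the hindered aryl benzyl ether is cleaved. The fallback would set out from 17 and come back at 18 and makes no new compound (F0). Lewis-acid debenzylation with BCl3 and pentamethylbenzene as benzyl cation scavenger (CH2Cl2, −78 °C) should cleave the benzyl ester and the benzyl ether that lies ortho to two carbonyl groups. The methyl ether, whose oxygen is outside the boron chelate, should survive at this temperature.

Further compounds

F1 | step 10 | potassium salt of benzyl 3-formyl-2,4-dihydroxy-6-methyl-5-(sulfooxy)benzoate | Cc1c(OS(=O)(=O)[O-])c(O)c(C=O)c(O)c1C(=O)OCc1ccccc1.[K+]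
F2 | step 10 | benzyl 3-formyl-2,4,5-trihydroxy-6-methylbenzoate | Cc1c(O)c(O)c(C=O)c(O)c1C(=O)OCc1ccccc1
F3 | step 6 | 2-(benzyloxy)-3-(5,5-dimethyl-1,3-dioxan-2-yl)-4-methoxy-6-methylbenzoyl chloride | O=C(Cl)c1c(C)cc(OC)c(C2OCC(C)(C)CO2)c1OCc1ccccc1
F0 | step 11 | none | none
A1 | direct plan | 3-formyl-2-hydroxy-4-methoxy-6-methylbenzoic acid | COc1cc(C)c(C(=O)O)c(O)c1C=O
A2 | direct plan | tert-butyl 3-formyl-2,4,5-trihydroxy-6-methylbenzoate | CC(C)(C)OC(=O)c1c(C)c(O)c(O)c(C=O)c1O
A3 | direct plan | tert-butyl 3-formyl-5-[(3-formyl-2-hydroxy-4-methoxy-6-methylbenzoyl)oxy]-2,4-dihydroxy-6-methylbenzoate | COc1cc(C)c(C(=O)Oc2c(C)c(C(=O)OC(C)(C)C)c(O)c(C=O)c2O)c(O)c1C=O
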